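The quinone ring is disconnected at both C(=O)–C(OMe) bonds, C1–C2 and C3–C4. The dioxygenated C2=C3 edge is treated as a dialkoxyalkyne and the C4–C5(chromanyl)=C6–C1 enedione as a maleoyl unit. Strain-release insertion of cobalt into a 3-(chroman-3-yl)cyclobutenedione gives a cobaltacyclopentenedione. In the key step this takes up di-tert-butoxyethyne and reductively eliminates, forming both bonds and the whole quinone ring in one operation. The single stereocentre, C3 of the dihydropyran ring, is set earlier by iridium-catalysed asymmetric hydrogenation of a 2H-chromene allylic alcohol. The tert-butyl groups are exchanged for methyl at the end.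

Key step: step 10

Assumption: di-tert-butoxyethyne is taken as a purchasable, storable dialkoxyalkyne; otherwise it would be made from trans-2,3-dichloro-1,4-dioxane by the standard substitution/elimination sequence.

Step 1
Reactants: 1 2-hydroxy-3,4-dimethoxybenzaldehyde
Product: 3 2,5-dihydroxy-3,4-dimethoxybenzaldehyde, via aryl sulfate potassium salt 2 (not isolated)
Conditions: K2S2O8, 10% aq NaOH, 0→20 °C; then aq HCl, 85 °C
Reagents that add atoms: potassium peroxodisulfate, [K+].[K+].[O-]S(=O)(=O)OOS(=O)(=O)[O-]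
Why: Elbs persulfate oxidation: the phenolate attacks peroxodisulfate through C5, the only free ortho/para position, and acid hydrolysis of the aryl sulfate should give the hydroquinone without touching the aldehyde.

Step 2
Reactants: 3 2,5-dihydroxy-3,4-dimethoxybenzaldehyde
Product: 4 5-(benzyloxy)-2-hydroxy-3,4-dimethoxybenzaldehyde
Conditions: BnBr (1 equiv), K2CO3 (1 equiv), DMF, 25 °C
Reagents that add atoms: benzyl bromide, BrCc1ccccc1
Why: Williamson etherification; the 2-OH is hydrogen-bonded to the formyl group and flanked on both sides, so the 5-OH should be benzylated selectively.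

Step 3
Reactants: 4 5-(benzyloxy)-2-hydroxy-3,4-dimethoxybenzaldehyde; 5 acrolein
Product: 6 6-(benzyloxy)-7,8-dimethoxy-2H-chromene-3-carbaldehyde
Conditions: K2CO3, 1,4-dioxane, 100 °C
Reagents that add atoms: none
Why: Oxa-Michael addition of the phenoxide to acrolein followed by intramolecular aldol condensation, the standard salicylaldehyde–acrolein annulation, should close the pyran ring.

Step 4
Reactants: 6 6-(benzyloxy)-7,8-dimethoxy-2H-chromene-3-carbaldehyde
Product: 7 [6-(benzyloxy)-7,8-dimethoxy-2H-chromen-3-yl]methanol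
Conditions: NaBH4, CeCl3·7H2O, MeOH, 0 °C
Reagents that add atoms: none
Why: Luche 1,2-reduction of the enal should give the allylic alcohol and leave the styrene-type C3=C4 bond intact.

Step 5
Reactants: 7 [6-(benzyloxy)-7,8-dimethoxy-2H-chromen-3-yl]methanol
Product: 8 [(3S)-6-(benzyloxy)-7,8-dimethoxy-3,4-dihydro-2H-chromen-3-yl]methanol
Conditions: [Ir(cod)(tBu-PHOX)][B(C6H3(CF3)2)4] (1 mol%), H2 (50 bar), CH2Cl2, 25 °C
Reagents that add atoms: none
Why: Asymmetric hydrogenation of a trisubstituted cinnamyl-type allylic alcohol with an iridium phosphine–oxazoline catalyst; the ligand controls the face of H2 delivery to C3=C4 and so sets C3 (the ligand antipode that gives the 3S alcohol is selected in a test run), and the benzyl ether should survive the homogeneous catalyst.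

Step 6
Reactants: 8 [(3S)-6-(benzyloxy)-7,8-dimethoxy-3,4-dihydro-2H-chromen-3-yl]methanol
Product: 10 (3S)-6-(benzyloxy)-3-ethynyl-7,8-dimethoxy-3,4-dihydro-2H-chromene, via (3R)-chromane-3-carbaldehyde 9 (not isolated)
Conditions: Dess–Martin periodinane, CH2Cl2, 0→25 °C; filter, concentrate; then TMSCHN2/n-BuLi, THF, −78→0 °C
Reagents that add atoms: (trimethylsilyl)diazomethane, C[Si](C)(C)C=[N+]=[N-]
Why: Dess–Martin oxidation gives the configurationally labile aldehyde without base, and the Colvin rearrangement with lithiated TMS-diazomethane at −78 °C (addition, Peterson-type elimination, 1,2-hydrogen shift of the alkylidene carbene) should homologate it to the alkyne without epimerisation; the S→R→S change is only a change in CIP priorities.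

Step 7
Reactants: 10 (3S)-6-(benzyloxy)-3-ethynyl-7,8-dimethoxy-3,4-dihydro-2H-chromene
Product: 11 3-[(3S)-6-(benzyloxy)-7,8-dimethoxy-3,4-dihydro-2H-chromen-3-yl]-4,4-dichlorocyclobut-2-en-1-one
Conditions: Cl3CCOCl, Zn(Cu), Et2O–DME, 25 °C
Reagents that add atoms: trichloroacetyl chloride, ClC(=O)C(Cl)(Cl)Cl
Why: [2+2] cycloaddition of dichloroketene (from zinc dechlorination of trichloroacetyl chloride) to a terminal alkyne; the terminal carbon bonds to the ketene carbonyl carbon, which should give the 3-substituted 4,4-dichlorocyclobutenone regioselectively.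

Step 8
Reactants: 11 3-[(3S)-6-(benzyloxy)-7,8-dimethoxy-3,4-dihydro-2H-chromen-3-yl]-4,4-dichlorocyclobut-2-en-1-one
Product: 12 3-[(3S)-6-(benzyloxy)-7,8-dimethoxy-3,4-dihydro-2H-chromen-3-yl]cyclobut-3-ene-1,2-dione
Conditions: CF3CO2Ag (2.2 equiv), THF–H2O, 0→25 °C, dark
Reagents that add atoms: water, O
Why: Silver-assisted hydrolysis of the allylic, α-keto gem-dichloride (ionisation to a chlorocyclobutenyl cation, capture by water, loss of HCl) should give the cyclobutenedione under conditions that spare the benzyl ether and the electron-rich arene, which the usual concentrated-acid hydrolysis of such dichlorides would not.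

Step 9
Reactants: 12 3-[(3S)-6-(benzyloxy)-7,8-dimethoxy-3,4-dihydro-2H-chromen-3-yl]cyclobut-3-ene-1,2-dione
Product: 14 chloro(dimethylglyoxime)(pyridine)cobalt maleoyl complex, a 3-[(3S)-chroman-3-yl]-1-cobaltacyclopent-3-ene-2,5-dione of trivalent cobalt, via bis(triphenylphosphine) chloro maleoylcobalt complex 13 (not isolated)
Conditions: ClCo(PPh3)3, benzene, 25 °C; then dimethylglyoxime, pyridine, 25 °C
Reagents that add atoms: chlorotris(triphenylphosphine)cobalt ClCo(PPh3)3, Cl[Co-3]([P+](c1ccccc1)(c1ccccc1)c1ccccc1)([P+](c1ccccc1)(c1ccccc1)c1ccccc1)[P+](c1ccccc1)(c1ccccc1)c1ccccc1; dimethylglyoxime, CC(=NO)C(C)=NO; pyridine, c1ccncc1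
Why: Oxidative addition of monovalent cobalt into the strained C1–C2 bond between the two carbonyl groups (strain release of the four-membered ring) gives the maleoyl metallacycle of trivalent cobalt, and exchange of the phosphines for dimethylglyoxime and pyridine should give the air-stable octahedral complex.

Step 10
Reactants: 14 chloro(dimethylglyoxime)(pyridine)cobalt maleoyl complex; 15 di-tert-butoxyethyne
Product: 17 5-[(3S)-6-(benzyloxy)-7,8-dimethoxy-3,4-dihydro-2H-chromen-3-yl]-2,3-di-tert-butoxycyclohexa-2,5-diene-1,4-dione, via cationic acetonitrile maleoylcobalt tetrafluoroborate 16 (not isolated)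
Conditions: AgBF4, CH2Cl2–MeCN, 0 °C, filter; then 15, 2,6-di-tert-butylpyridine (cat.), 0→25 °C
Reagents that add atoms: none
Why: Chloride abstraction opens a site on the trivalent-cobalt bis-acyl, the electron-rich alkyne coordinates and inserts into one Co–acyl bond (first C(=O)–C(O-t-Bu) bond, seven-membered cobaltacycle), and C–C reductive elimination forms the second C(=O)–C(O-t-Bu) bond and releases monovalent cobalt. The closest known reaction type is the benzoquinone synthesis from maleoylcobalt dimethylglyoxime complexes and alkynes under Lewis-acid or silver activation, which accepts alkoxyalkynes; the cobaltacycle itself comes from strain-release opening of the four-membered dione. The six-membered quinone ring is closed by reductive elimination from the cobaltacycloheptadienedione, formally a [4+2] union of the four-carbon maleoyl unit and the two-carbon alkyne. No stereocentre is created, and C3 of the dihydropyran ring is remote from the metal and not epimerisable under these non-basic conditions. Regiochemistry is not an issue because the alkyne is symmetric; the selectivity needed is insertion ahead of acid-induced loss of isobutene from the ynol ether, which pre-forming and filtering the cation, the hindered base and the low temperature should secure.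

Step 11
Reactants: 17 5-[(3S)-6-(benzyloxy)-7,8-dimethoxy-3,4-dihydro-2H-chromen-3-yl]-2,3-di-tert-butoxycyclohexa-2,5-diene-1,4-dione
Product: 19 5-[(3S)-6-(benzyloxy)-7,8-dimethoxy-3,4-dihydro-2H-chromen-3-yl]-2,3-dimethoxycyclohexa-2,5-diene-1,4-dione, via 2,3-dihydroxyquinone 18 (not isolated)
Conditions: TFA, CH2Cl2, 0 °C; evaporate; then TMSCHN2, toluene–MeOH, 0 °C
Reagents that add atoms: (trimethylsilyl)diazomethane, C[Si](C)(C)C=[N+]=[N-]
Why: Acidolysis of the two tert-butyl vinylogous esters (E1 loss of isobutene) followed by O-methylation of the strongly acidic hydroxyquinone with the diazoalkane, which protonation directs to the oxygens that carried the protons; the aryl benzyl ether should survive brief cold TFA.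

Step 12
Reactants: 19 5-[(3S)-6-(benzyloxy)-7,8-dimethoxy-3,4-dihydro-2H-chromen-3-yl]-2,3-dimethoxycyclohexa-2,5-diene-1,4-dione
Product: 21 5-[(3S)-6-hydroxy-7,8-dimethoxy-3,4-dihydro-2H-chromen-3-yl]-2,3-dimethoxycyclohexa-2,5-diene-1,4-dione, via hydroquinone 20 (not isolated)
Conditions: H2 (1 atm), Pd/C, EtOAc, 25 °C; then air, 25 °C
Reagents that add atoms: none
Why: Hydrogenolysis of the benzyl ether over palladium also reduces the quinone to the hydroquinone, which aerial oxidation over the same catalyst should return to the quinone while the mono-phenolic chromanol is left alone.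

Compound list
1 | 2-hydroxy-3,4-dimethoxybenzaldehyde | O=Cc1ccc(OC)c(OC)c1O | starting material
2 | potassium 5-formyl-4-hydroxy-2,3-dimethoxyphenyl sulfate | O=Cc1cc(OS(=O)(=O)[O-])c(OC)c(OC)c1O.[K+] | intermediate
3 | 2,5-dihydroxy-3,4-dimethoxybenzaldehyde | O=Cc1cc(O)c(OC)c(OC)c1O | intermediate
4 | 5-(benzyloxy)-2-hydroxy-3,4-dimethoxybenzaldehyde | O=Cc1cc(OCc2ccccc2)c(OC)c(OC)c1O | intermediate
5 | acrolein (prop-2-enal) | C=CC=O | starting material
6 | 6-(benzyloxy)-7,8-dimethoxy-2H-chromene-3-carbaldehyde | O=CC1=Cc2cc(OCc3ccccc3)c(OC)c(OC)c2OC1 | intermediate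
7 | [6-(benzyloxy)-7,8-dimethoxy-2H-chromen-3-yl]methanol | OCC1=Cc2cc(OCc3ccccc3)c(OC)c(OC)c2OC1 | intermediate
8 | [(3S)-6-(benzyloxy)-7,8-dimethoxy-3,4-dihydro-2H-chromen-3-yl]methanol | OC[C@H]1COc2c(cc(OCc3ccccc3)c(OC)c2OC)C1 | intermediate
9 | (3R)-6-(benzyloxy)-7,8-dimethoxy-3,4-dihydro-2H-chromene-3-carbaldehyde | O=C[C@H]1COc2c(cc(OCc3ccccc3)c(OC)c2OC)C1 | intermediate
10 | (3S)-6-(benzyloxy)-3-ethynyl-7,8-dimethoxy-3,4-dihydro-2H-chromene | C#C[C@H]1COc2c(cc(OCc3ccccc3)c(OC)c2OC)C1 | intermediate
11 | 3-[(3S)-6-(benzyloxy)-7,8-dimethoxy-3,4-dihydro-2H-chromen-3-yl]-4,4-dichlorocyclobut-2-en-1-one | O=C1C=C([C@H]2COc3c(cc(OCc4ccccc4)c(OC)c3OC)C2)C1(Cl)Cl | intermediate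
12 | 3-[(3S)-6-(benzyloxy)-7,8-dimethoxy-3,4-dihydro-2H-chromen-3-yl]cyclobut-3-ene-1,2-dione | O=C1C=C([C@H]2COc3c(cc(OCc4ccccc4)c(OC)c3OC)C2)C1=O | intermediate
13 | chlorobis(triphenylphosphine)cobalt maleoyl complex: 1-chloro-1,1-bis(triphenylphosphine)-3-[(3S)-6-(benzyloxy)-7,8-dimethoxy-3,4-dihydro-2H-chromen-3-yl]-1-cobaltacyclopent-3-ene-2,5-dione (trivalent cobalt) | O=C1C=C([C@H]2COc3c(cc(OCc4ccccc4)c(OC)c3OC)C2)C(=O)[Co-2]1(Cl)([P+](c5ccccc5)(c5ccccc5)c5ccccc5)[P+](c6ccccc6)(c6ccccc6)c6ccccc6 | intermediate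
14 | chloro(dimethylglyoxime-N,N')(pyridine)cobalt maleoyl complex: 1-chloro-1-(dimethylglyoxime)-1-(pyridine)-3-[(3S)-6-(benzyloxy)-7,8-dimethoxy-3,4-dihydro-2H-chromen-3-yl]-1-cobaltacyclopent-3-ene-2,5-dione (trivalent cobalt) | O=C1C=C([C@H]2COc3c(cc(OCc4ccccc4)c(OC)c3OC)C2)C(=O)[Co-3]15(Cl)([n+]6ccccc6)[N+](O)=C(C)C(C)=[N+]5O | intermediate
15 | di-tert-butoxyethyne | CC(C)(C)OC#COC(C)(C)C | starting material
16 | (acetonitrile)(dimethylglyoxime-N,N')(pyridine)cobalt maleoyl cation tetrafluoroborate, the chloride-free analogue of 14 (trivalent cobalt) | O=C1C=C([C@H]2COc3c(cc(OCc4ccccc4)c(OC)c3OC)C2)C(=O)[Co-3]15([N+]#CC)([n+]6ccccc6)[N+](O)=C(C)C(C)=[N+]5O.F[B-](F)(F)F | intermediate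
17 | 5-[(3S)-6-(benzyloxy)-7,8-dimethoxy-3,4-dihydro-2H-chromen-3-yl]-2,3-di-tert-butoxycyclohexa-2,5-diene-1,4-dione | CC(C)(C)OC1=C(OC(C)(C)C)C(=O)C([C@H]2COc3c(cc(OCc4ccccc4)c(OC)c3OC)C2)=CC1=O | intermediate
18 | 5-[(3S)-6-(benzyloxy)-7,8-dimethoxy-3,4-dihydro-2H-chromen-3-yl]-2,3-dihydroxycyclohexa-2,5-diene-1,4-dione | OC1=C(O)C(=O)C([C@H]2COc3c(cc(OCc4ccccc4)c(OC)c3OC)C2)=CC1=O | intermediate
19 | 5-[(3S)-6-(benzyloxy)-7,8-dimethoxy-3,4-dihydro-2H-chromen-3-yl]-2,3-dimethoxycyclohexa-2,5-diene-1,4-dione | COC1=C(OC)C(=O)C([C@H]2COc3c(cc(OCc4ccccc4)c(OC)c3OC)C2)=CC1=O | intermediate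
20 | 5-[(3S)-6-hydroxy-7,8-dimethoxy-3,4-dihydro-2H-chromen-3-yl]-2,3-dimethoxybenzene-1,4-diol | COc1c(OC)c(O)c([C@H]2COc3c(cc(O)c(OC)c3OC)C2)cc1O | intermediate
21 | 5-[(3S)-6-hydroxy-7,8-dimethoxy-3,4-dihydro-2H-chromen-3-yl]-2,3-dimethoxycyclohexa-2,5-diene-1,4-dione | COC1=C(OC)C(=O)C([C@H]2COc3c(cc(O)c(OC)c3OC)C2)=CC1=O | target

Total step count: 12. Longest linear sequence: 12 steps (from 1 to 21).

Steps most likely to fail

Step 10. The dialkoxyalkyne may be consumed by protonolysis or retro-ene loss of isobutene before it inserts, or insertion into the cobalt–acyl bond may be slowed by the two tert-butoxy groups. The fallback sets out from alkyne 10 and comes back at 19. Deprotonation of 10 (n-BuLi, THF, −78 °C) and 1,2-addition of the acetylide to dimethyl squarate would give 4-{[(3S)-6-(benzyloxy)-7,8-dimethoxy-3,4-dihydro-2H-chromen-3-yl]ethynyl}-4-hydroxy-2,3-dimethoxycyclobut-2-en-1-one F1 (carbinol centre formed as a mixture and lost in the next operation). Its Moore rearrangement in refluxing p-xylene (electrocyclic opening to the alkynylketene, ring closure, hydrogen transfer) should give quinone 19 directly. This route builds the quinone ring through its other two C–C bonds and bypasses the cobalt chemistry.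

Step 8. Ionisation of the gem-dichloride may be incomplete, or electrocyclic ring opening and chlorine migration of the strained enone may outrun hydrolysis. The fallback sets out from alkyne 10 and comes back at 12. Acetone-sensitised [2+2] photocycloaddition of 10 with 4,5-dichloro-1,3-dioxol-2-one (dichlorovinylene carbonate) would give 6-[(3S)-6-(benzyloxy)-7,8-dimethoxy-3,4-dihydro-2H-chromen-3-yl]-1,5-dichloro-2,4-dioxabicyclo[3.2.0]hept-6-en-3-one F2 (cis ring fusion, facial mixture, inconsequential). Hydrolysis in aqueous dioxane at 25 °C should then release cyclobutenedione 12 without any silver salt or strong acid.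

Step 11. The free 2,3-dihydroxyquinone may tautomerise and be alkylated on the wrong oxygen to give ortho-quinone ethers, or the diazoalkane may add as a dipole across the quinone C5=C6 bond. The fallback sets out from 17 and comes back at 19. Acid-catalysed exchange in methanol (H2SO4 cat., HC(OMe)3, MeOH, 50 °C) would remove the tert-butyl groups and then etherify the vinylogous acid with methanol in a Fischer-type manner, in one pot and without an alkylating agent. This fallback makes no new compound (F0).

Further compounds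
F1 | step 10 | 4-{[(3S)-6-(benzyloxy)-7,8-dimethoxy-3,4-dihydro-2H-chromen-3-yl]ethynyl}-4-hydroxy-2,3-dimethoxycyclobut-2-en-1-one | COC1=C(OC)C(O)(C#C[C@H]2COc3c(cc(OCc4ccccc4)c(OC)c3OC)C2)C1=O
F2 | step 8 | 6-[(3S)-6-(benzyloxy)-7,8-dimethoxy-3,4-dihydro-2H-chromen-3-yl]-1,5-dichloro-2,4-dioxabicyclo[3.2.0]hept-6-en-3-one | O=C1OC2(Cl)C=C([C@H]3COc4c(cc(OCc5ccccc5)c(OC)c4OC)C3)C2(Cl)O1
F0 | step 11 | none | none
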